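The numbers in the tables are simulated for an exercise, and the scatter is random.

**Common capture.** If target and other capture product are both caught from one common intermediate, dividing their two rates removes time and the intermediate: d[target]/d[other capture product] = s·[first nucleophile]/[second nucleophile].

in all of them: substrate 0.050 M
- west: first nucleophile 0.10 M; second nucleophile 0.050 M; run made earlier
- north-east: first nucleophile 0.17 M; second nucleophile 0.050 M; run made earlier
- flask: first nucleophile 0.0750 M; second nucleophile 0.0500 M; time 3.0 d

| run | time / d | target / % | other capture product / % | substrate / % |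
|---|---|---|---|---|
| west | 0.125 | 2.5 | 0.2 | 95.1 |
| west | 0.333 | 6.3 | 1.5 | 88.1 |
| west | 0.625 | 11.4 | 3.2 | 77.6 |
| west | 1.04 | 17.0 | 4.9 | 66.3 |
| west | 1.67 | 23.7 | 6.9 | 51.1 |
| west | 2.08 | 28.2 | 8.1 | 42.4 |
| west | 2.50 | 31.2 | 9.2 | 36.5 |
| north-east | 0.333 | 8.4 | 0.8 | 87.0 |
| north-east | 0.625 | 14.1 | 2.5 | 78.0 |
| north-east | 1.04 | 21.6 | 4.0 | 65.3 |
| north-east | 1.25 | 25.1 | 4.6 | 60.0 |
| north-east | 1.67 | 30.1 | 5.1 | 51.2 |
| north-east | 2.08 | 35.1 | 6.5 | 42.8 |
| north-east | 2.50 | 39.9 | 6.8 | 36.6 |

(each reading ± 0.3 percentage points)

- share of target in target plus other capture product at 1.5 h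
- share of target in target plus other capture product at 3.0 d
- which of target and other capture product there is more of at 3.0 d

**Reading s.** The last readings, taken with the charge ratios, give 1.70 in the west run and 1.73 in the north-east run. Their mean reading is 1.71, the selectivity factor: target formed per other capture product formed at equal nucleophile concentrations.

**Bench rule.** For the flask, s times the charge ratio gives a product ratio of 2.57, so my reckoning puts the share of target at 72.0 %, at 1.5 h and at 3.0 d alike.

**Its border.** The charge ratio stands in for the present ratio only at first. A target yield like the west run's last 31.2 % takes 20.8 % of the flask's first nucleophile charge, so the late figure is a start value. At the early end, the first west reading of other capture product is 0.2 %, with a scatter of 0.3 percentage points, where the rule expects 0.731 %.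

**The forecast.** It gives 91 % early, 72 % late and target in the lead, on the ground that “Other capture product lags by about 0.1 d”. Its early share is higher than my reckoned 72.0 %.

**The result.** The flask gives 72.5 % at 1.5 h, beside the reckoned 72.0 %, and 71.6 % at 3.0 d. At 3.0 d, target stands at 29.1 % and other capture product at 11.5 %.

    substrate → intermediate (k = 2.80 × 10⁻⁴ min⁻¹)
    first nucleophile + intermediate → target (k = 0.440 M⁻¹ min⁻¹)
    intermediate → side product (k = 9.50 × 10⁻⁴ min⁻¹)
    second nucleophile + intermediate → other capture product (k = 0.250 M⁻¹ min⁻¹)
    intermediate → solvolysis product (k = 0.0290 min⁻¹)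

**Neighbour flask.** In a neighbour flask with 0.12 M of second nucleophile, s gives a start ratio of 1.07 and a share of 51.7 %. That neighbour flask gives 52.4 % at 1.5 h and 51.5 % at 3.0 d, with target at 23.9 % and other capture product at 22.5 %.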